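A direct plan would acylate resorcinol A1 with 3,5-dimethoxyphenylacetic acid A2 to give the deoxybenzoin A3, reduce it and let the benzylic cation alkylate a second resorcinol to give the achiral bis-resorcinol A4, brominate one of its two enantiotopic rings under a chiral phosphoric acid to give A5, attach the styryl arm by Heck reaction with 3,5-dimethoxystyrene A6 to give A7, and end with BBr3. Its weakest steps would be:
- The desymmetrising bromination of A4: the only stereocentre would rest on a reaction without precedent that must tell two identical resorcinol rings apart, with dibromination and attack on the dimethoxyphenyl ring competing.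
- The cation alkylation that makes A4: the ionised carbinol has β-hydrogens, so it would lose a proton to the stilbene, attack resorcinol at C2 as well as C4, and oligomerise; only a large excess of A1 would hold this back.
- The closing BBr3 demethylation of A7: strong acid on a 2,4-dihydroxystilbene and a doubly benzylic methine invites alkene protonation, cyclisation and retro-Friedel–Crafts loss of configuration.

**Retrosynthetic overview**
- Rings A and D are both 5-substituted resorcinols (C1 between two CH, OH on C3 and C5), the pattern of a cyclised 2,4,6-triketone. Each is cut at C1–C2 and C1–C6 into an acyl carbon (future C1) and acetylacetone (C2–C6 and both oxygens).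
- For ring D the acyl carbon is C2 of a 4-aryl-3,4-dihydrocoumarin: the lactone oxygen is the 2-OH oxygen of ring C, the benzo ring is ring C, C3 is the CH2, C4 is the stereocentre. For ring A it is the carbonyl of an acrylic Weinreb amide at C4 of ring B.
- The lactone comes from the MOM ether of umbelliferone and a ring B boronic acid by rhodium/(R)-Segphos conjugate addition. The catalyst chooses a face of a coumarin and never has to tell ring B from ring C.
- Ring order: B and C are bought (4,6-dibromoresorcinol, umbelliferone), the lactone is a temporary ring, and A and D are closed together in the last C–C bond-forming step, which also opens the lactone and frees the 2-OH of ring C.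
- Avoided by design: no benzylic cation, no selection between enantiotopic rings, no aryl methyl ethers. Rings A and D are formed as free phenols, and three MOM acetals remain for a mild final step.

Key step: step 6

Remark: ring A is the 3,5-dihydroxyphenyl on the alkene, ring B the central resorcinol, ring C the 2,4-dihydroxyphenyl on the stereocentre, ring D the 3,5-dihydroxyphenyl on CH2. (R)-Segphos is assumed to keep, with the ortho-alkoxyaryl donor, the facial sense it shows in aryl additions to coumarin; its enantiomer is equally available.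

**Step 1**
Reactants: 1 4,6-dibromobenzene-1,3-diol (4,6-dibromoresorcinol)
Product: 2 1,5-dibromo-2,4-bis(methoxymethoxy)benzene
Conditions: MOMCl (2.5 equiv), i-Pr2NEt (3 equiv), DMF, 0 °C → rt
Reagents that add atoms: chloromethyl methyl ether, COCCl
Why: O-alkylation of both phenols by the α-chloro ether (MOM acetal formation) is fast with a hindered amine base, and the small acetal should not hinder the later reactions ortho to it; no stereocentre is formed.

**Step 2**
Reactants: 2 1,5-dibromo-2,4-bis(methoxymethoxy)benzene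
Product: 4 [5-bromo-2,4-bis(methoxymethoxy)phenyl]boronic acid, via aryllithium 3 (not isolated)
Conditions: n-BuLi (1.05 equiv), THF, −78 °C, 10 min; B(OiPr)3 (1.5 equiv), −78 → 0 °C; 1 M HCl to pH 5, 0 °C
Reagents that add atoms: triisopropyl borate, CC(C)OB(OC(C)C)OC(C)C; water, O
Why: Bromine–lithium exchange at one of the two equivalent C–Br bonds is far faster than deprotonation, the aryllithium is held by the ortho MOM oxygen and is trapped by the borate (electrophilic borylation, then hydrolysis), and one equivalent of n-BuLi leaves the second bromide for the later Heck reaction.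

**Step 3**
Reactants: 5 7-hydroxy-2H-chromen-2-one (umbelliferone)
Product: 6 7-(methoxymethoxy)-2H-chromen-2-one
Conditions: MOMCl (1.5 equiv), i-Pr2NEt (2 equiv), DMF, 0 °C → rt
Reagents that add atoms: chloromethyl methyl ether, COCCl
Why: O-alkylation of the only hydroxyl (MOM acetal formation) masks the 7-oxygen, whose phenoxide would otherwise push electrons into C4 and shut down the conjugate addition.

**Step 4**
Reactants: 4 [5-bromo-2,4-bis(methoxymethoxy)phenyl]boronic acid; 6 7-(methoxymethoxy)-2H-chromen-2-one
Product: 7 (4S)-4-[5-bromo-2,4-bis(methoxymethoxy)phenyl]-7-(methoxymethoxy)-3,4-dihydro-2H-chromen-2-one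
Conditions: Rh(acac)(C2H4)2 (3 mol %), (R)-Segphos (3.3 mol %), 4 (3 equiv), 1,4-dioxane–H2O 10:1, 60 °C, Ar
Reagents that add atoms: none
Why: Hayashi–Miyaura rhodium-catalysed asymmetric conjugate addition, in which the aryl–rhodium species from transmetalation adds across C3=C4 of the coumarin on the face left open by (R)-Segphos and the oxa-π-allyl intermediate is hydrolysed; this ligand gives (R)-4-arylchroman-2-ones from coumarin, and the same face is named (4S) here because ring B outranks C4a, while the C–Br bond is inert to monovalent rhodium.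

**Step 5**
Reactants: 7 (4S)-4-[5-bromo-2,4-bis(methoxymethoxy)phenyl]-7-(methoxymethoxy)-3,4-dihydro-2H-chromen-2-one; 8 N-methoxy-N-methylprop-2-enamide
Product: 9 (2E)-N-methoxy-3-{5-[(4S)-7-(methoxymethoxy)-2-oxo-3,4-dihydro-2H-chromen-4-yl]-2,4-bis(methoxymethoxy)phenyl}-N-methylprop-2-enamide
Conditions: Pd(OAc)2 (5 mol %), [(t-Bu)3PH]BF4 (10 mol %), Cy2NMe (2 equiv), 8 (1.5 equiv), 1,4-dioxane, 80 °C, Ar
Reagents that add atoms: none
Why: Mizoroki–Heck reaction in which zerovalent palladium bearing P(t-Bu)3 inserts into the electron-rich C–Br bond, and syn-carbopalladation at the terminal carbon of the acrylamide followed by syn-β-hydride elimination gives the (E)-alkene; the lactone and the non-acidic stereocentre are untouched by the amine base.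

**Step 6**
Reactants: 9 (2E)-N-methoxy-3-{5-[(4S)-7-(methoxymethoxy)-2-oxo-3,4-dihydro-2H-chromen-4-yl]-2,4-bis(methoxymethoxy)phenyl}-N-methylprop-2-enamide; 10 pentane-2,4-dione (acetylacetone)
Product: 13 5-[(E)-2-{5-[(1S)-2-(3,5-dihydroxyphenyl)-1-[2-hydroxy-4-(methoxymethoxy)phenyl]ethyl]-2,4-bis(methoxymethoxy)phenyl}ethenyl]benzene-1,3-diol, via dilithioacetylacetone 11 (not isolated), via open-chain bis-triketone 12 (not isolated)
Conditions: 10 (5 equiv), LiN(i-Pr)2 (10 equiv), THF, −78 → 0 °C; 9, −78 °C → rt; then degassed 2 M aq. KOH–MeOH 1:1, 25 → 50 °C, Ar; 1 M HCl to pH 5, 0 °C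
Reagents that add atoms: none
Why: Dilithioacetylacetone attacks through its terminal carbanion at the lactone carbonyl (an aryl ester, the phenoxide of ring C leaves) and at the Weinreb amide carbonyl (1,2-addition held as the chelate until quench), which is the terminal acylation of β-diketone dianions by esters and amides and gives bis-triketone 12 on addition of water. In aqueous KOH each 2,4,6-triketone arm closes by a 6-(enolendo)-exo-trig aldol addition of its terminal methyl carbon onto the carbonyl that carries the arm (the former lactone carbon for ring D, the former amide carbon for ring A), and loss of water with enolisation gives the 5-substituted resorcinol; this is the classical base cyclisation of heptane-2,4,6-trione to orcinol and the way stilbene synthase builds ring A. No stereocentre is formed, and the (S) centre is β to the carbonyl, has no acidic hydrogen and no leaving group, so neither the dianion nor hydroxide should touch it. The selectivity needed is methyl-as-nucleophile in the ring D arm, where the CH2 next to the stereocentre could instead add to the acetyl carbonyl and give a 4-substituted 5-methylresorcinol: that carbon is shielded by the diarylmethine and its closure would wedge this group between OH and CH3, whereas the cinnamoyl arm has no second enolisable terminus. Aromatisation is irreversible and should drain the reversible side equilibria (hemiketal with the ring C phenoxide, oxa-Michael adduct of the enone).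

**Step 7**
Reactants: 13 5-[(E)-2-{5-[(1S)-2-(3,5-dihydroxyphenyl)-1-[2-hydroxy-4-(methoxymethoxy)phenyl]ethyl]-2,4-bis(methoxymethoxy)phenyl}ethenyl]benzene-1,3-diol
Product: 14 4-[(1S)-1-(2,4-dihydroxyphenyl)-2-(3,5-dihydroxyphenyl)ethyl]-6-[(E)-2-(3,5-dihydroxyphenyl)ethenyl]benzene-1,3-diol
Conditions: HCl (0.5 M in MeOH), MeOH–THF, 30 °C, Ar
Reagents that add atoms: none
Why: Acid-catalysed acetal exchange (MOM methanolysis) runs through the oxocarbenium ion of the protecting group, which methanol captures as dimethoxymethane, at an acidity and temperature too low to protonate the stilbene or to ionise the C–H stereocentre.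

**Compound list**
1 | 4,6-dibromobenzene-1,3-diol (4,6-dibromoresorcinol) | Oc1cc(O)c(Br)cc1Br | starting material
2 | 1,5-dibromo-2,4-bis(methoxymethoxy)benzene | COCOc1cc(OCOC)c(Br)cc1Br | intermediate
3 | [5-bromo-2,4-bis(methoxymethoxy)phenyl]lithium (not isolated) | [Li]c1cc(Br)c(OCOC)cc1OCOC | intermediate
4 | [5-bromo-2,4-bis(methoxymethoxy)phenyl]boronic acid | OB(O)c1cc(Br)c(OCOC)cc1OCOC | intermediate
5 | 7-hydroxy-2H-chromen-2-one (umbelliferone) | O=c1ccc2ccc(O)cc2o1 | starting material
6 | 7-(methoxymethoxy)-2H-chromen-2-one | COCOc1ccc2ccc(=O)oc2c1 | intermediate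
7 | (4S)-4-[5-bromo-2,4-bis(methoxymethoxy)phenyl]-7-(methoxymethoxy)-3,4-dihydro-2H-chromen-2-one | Brc1cc([C@@H](CC(=O)O2)c3ccc(OCOC)cc32)c(OCOC)cc1OCOC | intermediate
8 | N-methoxy-N-methylprop-2-enamide | C=CC(=O)N(C)OC | starting material
9 | (2E)-N-methoxy-3-{5-[(4S)-7-(methoxymethoxy)-2-oxo-3,4-dihydro-2H-chromen-4-yl]-2,4-bis(methoxymethoxy)phenyl}-N-methylprop-2-enamide | CON(C)C(=O)/C=C/c1cc([C@@H](CC(=O)O2)c3ccc(OCOC)cc32)c(OCOC)cc1OCOC | intermediate
10 | pentane-2,4-dione (acetylacetone) | CC(=O)CC(C)=O | starting material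
11 | dilithium salt of the pentane-2,4-dione 1,3-dianion (dilithioacetylacetone, not isolated) | [Li+].[Li+].[CH2-]C(=O)[CH-]C(C)=O | intermediate
12 | (1E)-1-{5-[(1S)-1-[2-hydroxy-4-(methoxymethoxy)phenyl]-3,5,7-trioxooctyl]-2,4-bis(methoxymethoxy)phenyl}oct-1-ene-3,5,7-trione (not isolated) | CC(=O)CC(=O)CC(=O)/C=C/c1cc([C@@H](CC(=O)CC(=O)CC(C)=O)c2ccc(OCOC)cc2O)c(OCOC)cc1OCOC | intermediate
13 | 5-[(E)-2-{5-[(1S)-2-(3,5-dihydroxyphenyl)-1-[2-hydroxy-4-(methoxymethoxy)phenyl]ethyl]-2,4-bis(methoxymethoxy)phenyl}ethenyl]benzene-1,3-diol | Oc1cc(O)cc(/C=C/c2cc([C@@H](Cc3cc(O)cc(O)c3)c3ccc(OCOC)cc3O)c(OCOC)cc2OCOC)c1 | intermediate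
14 | 4-[(1S)-1-(2,4-dihydroxyphenyl)-2-(3,5-dihydroxyphenyl)ethyl]-6-[(E)-2-(3,5-dihydroxyphenyl)ethenyl]benzene-1,3-diol | Oc1cc(O)cc(/C=C/c2cc([C@@H](Cc3cc(O)cc(O)c3)c3ccc(O)cc3O)c(O)cc2O)c1 | target

**Count and risks**
Total steps: 7. Longest linear sequence: 6 steps (1, 2, 4, 5, 6, 7); step 3 is a one-step side branch.

The three steps most likely to fail:

Step 6. The ring D arm may close through the wrong terminus (the CH2 next to the stereocentre adding to the acetyl carbonyl), or hydroxide may cut the triketone arms by retro-Claisen cleavage before they aromatise; the conjugated cinnamoyl carbonyl may also accept the methyl carbanion too slowly. Fallback, from 9 back to 13: the terminal methyl carbanion of the trilithio salt of methyl 3,5-dioxohexanoate F1 (LiN(i-Pr)2, THF) would be acylated by both acyl groups of 9 to give the bis(3,5,7-trioxo ester) F2. In each arm the ester-flanked C2 methylene is then by far the most acidic terminus, so K2CO3 in MeOH at room temperature should close both rings by aldol condensation onto C7 to give the bis(methyl β-resorcylate) F3. Saponification (aq. KOH, 80 °C) to the diacid F4 and thermal decarboxylation of the two 6-substituted 2,4-dihydroxybenzoic acids (DMSO–H2O, 100 °C) would then give 13.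

Step 4. Protodeboronation of the electron-rich ortho-alkoxy boronic acid may outrun carbometalation of the donor-substituted coumarin, or the ortho substituent may erode the face selection. Fallback, from 4 and 6 back to 7: oxidative Heck arylation of 6 at C4 (Pd(OAc)2, 1,10-phenanthroline, O2, DMF) would give the 4-arylcoumarin F5. Copper hydride conjugate reduction (Cu(OAc)2·H2O, the enantiomer of DTBM-Segphos that delivers hydride to the face giving 4S, (EtO)2MeSiH, t-BuOH, toluene) would then set the stereocentre by C–H instead of C–C bond formation. Any lactol F6 from over-reduction would be returned to 7 with Ag2CO3 on Celite.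

Step 7. Protonation of the freed 2,4-dihydroxystilbene (with capture by methanol or by a resorcinol ring), or capture of the acetal-derived cation by rings A and D, may accompany the acetal cleavage. Fallback, from 13 back to 14: Me3SiOTf and 2,2′-bipyridyl in MeCN at 0 °C would exchange the three aryl MOM acetals, and silylate the free phenols, without any Brønsted acid to give the octakis(trimethylsilyl) ether F7, which water would hydrolyse to 14.

**Further compounds**
F1 | step 6 | methyl 3,5-dioxohexanoate | CC(=O)CC(=O)CC(=O)OC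
F2 | step 6 | methyl (8E)-9-{5-[(1S)-1-[2-hydroxy-4-(methoxymethoxy)phenyl]-9-methoxy-3,5,7,9-tetraoxononyl]-2,4-bis(methoxymethoxy)phenyl}-3,5,7-trioxonon-8-enoate | COC(=O)CC(=O)CC(=O)CC(=O)/C=C/c1cc([C@@H](CC(=O)CC(=O)CC(=O)CC(=O)OC)c2ccc(OCOC)cc2O)c(OCOC)cc1OCOC
F3 | step 6 | methyl 2-[(E)-2-{5-[(1S)-2-[3,5-dihydroxy-2-(methoxycarbonyl)phenyl]-1-[2-hydroxy-4-(methoxymethoxy)phenyl]ethyl]-2,4-bis(methoxymethoxy)phenyl}ethenyl]-4,6-dihydroxybenzoate | COC(=O)c1c(O)cc(O)cc1/C=C/c1cc([C@@H](Cc2cc(O)cc(O)c2C(=O)OC)c2ccc(OCOC)cc2O)c(OCOC)cc1OCOC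
F4 | step 6 | 2-[(E)-2-{5-[(1S)-2-(2-carboxy-3,5-dihydroxyphenyl)-1-[2-hydroxy-4-(methoxymethoxy)phenyl]ethyl]-2,4-bis(methoxymethoxy)phenyl}ethenyl]-4,6-dihydroxybenzoic acid | OC(=O)c1c(O)cc(O)cc1/C=C/c1cc([C@@H](Cc2cc(O)cc(O)c2C(=O)O)c2ccc(OCOC)cc2O)c(OCOC)cc1OCOC
F5 | step 4 | 4-[5-bromo-2,4-bis(methoxymethoxy)phenyl]-7-(methoxymethoxy)-2H-chromen-2-one | O=c1cc(-c2cc(Br)c(OCOC)cc2OCOC)c2ccc(OCOC)cc2o1
F6 | step 4 | (4S)-4-[5-bromo-2,4-bis(methoxymethoxy)phenyl]-7-(methoxymethoxy)-3,4-dihydro-2H-chromen-2-ol (both configurations at C2) | Brc1cc([C@@H](CC(O)O2)c3ccc(OCOC)cc32)c(OCOC)cc1OCOC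
F7 | step 7 | octakis(trimethylsilyl) ether of 14, (1S) | C[Si](C)(C)Oc1cc(O[Si](C)(C)C)cc(/C=C/c2cc([C@@H](Cc3cc(O[Si](C)(C)C)cc(O[Si](C)(C)C)c3)c3ccc(O[Si](C)(C)C)cc3O[Si](C)(C)C)c(O[Si](C)(C)C)cc2O[Si](C)(C)C)c1
A1 | direct plan | benzene-1,3-diol (resorcinol) | Oc1cccc(O)c1
A2 | direct plan | 3,5-dimethoxyphenylacetic acid | COc1cc(CC(=O)O)cc(OC)c1
A3 | direct plan | 1-(2,4-dihydroxyphenyl)-2-(3,5-dimethoxyphenyl)ethan-1-one | COc1cc(CC(=O)c2ccc(O)cc2O)cc(OC)c1
A4 | direct plan | 4,4'-[2-(3,5-dimethoxyphenyl)ethane-1,1-diyl]di(benzene-1,3-diol) | COc1cc(CC(c2ccc(O)cc2O)c2ccc(O)cc2O)cc(OC)c1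
A5 | direct plan | 4-bromo-6-[(1S)-1-(2,4-dihydroxyphenyl)-2-(3,5-dimethoxyphenyl)ethyl]benzene-1,3-diol | Brc1cc([C@@H](Cc2cc(OC)cc(OC)c2)c2ccc(O)cc2O)c(O)cc1O
A6 | direct plan | 1-ethenyl-3,5-dimethoxybenzene (3,5-dimethoxystyrene) | C=Cc1cc(OC)cc(OC)c1
A7 | direct plan | 4-[(1S)-1-(2,4-dihydroxyphenyl)-2-(3,5-dimethoxyphenyl)ethyl]-6-[(E)-2-(3,5-dimethoxyphenyl)ethenyl]benzene-1,3-diol | COc1cc(OC)cc(/C=C/c2cc([C@@H](Cc3cc(OC)cc(OC)c3)c3ccc(O)cc3O)c(O)cc2O)c1
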